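**One-step zero.** In a one-step world the starting material and the coupling partner meet once per turnover, so the rate follows the first power of each, and an order of 1 is the zero of my scale. I asked how far the flasks stood from that zero.

| flask | starting material | coupling partner | free catalyst | time |
|---|---|---|---|---|
| red | 250 mM | 750 mM | 20.0 mM |  |
| grey | 250 mM | 750 mM | 10.0 mM |  |
| green | 250 mM | 2200 mM | 20.0 mM |  |
| amber | 500 mM | 750 mM | 20.0 mM |  |
| ochre | 250 mM | 250 mM | 40.0 mM | 180 s |

- red run (time / s: [product] / mM): 7.2: 2; 12: 7; 21: 19; 36: 32; 62: 56; 110: 98; 180: 161
- grey run (time / s: [product] / mM): 7.2: 0; 12: 5; 21: 2; 36: 11; 62: 20; 110: 51; 180: 93
- green run (time / s: [product] / mM): 7.2: 15; 12: 21; 21: 35; 36: 66; 62: 116; 110: 188; 180: 236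
- amber run (time / s: [product] / mM): 7.2: 13; 12: 15; 21: 42; 36: 70; 62: 137; 110: 259; 180: 385

(scatter of a reading: 3 mM)

- apparent order in [starting material] of the starting rate, round the charge of the red run (the rate where two percent of its starting material have turned into product) (one fixed amount of product, the same in the runs compared)
- apparent order in [coupling partner] of the starting rate, round the charge of the red run (the rate where two percent of its starting material have turned into product)
- product in the ochre run at 180 s, as a share of the starting material charged

- Overall: starting material + coupling partner -> product, with free catalyst as catalyst.
- Constant volume, constant temperature.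
- The analysis sees a species whether free or bound.
- An order is taken over about fifteen percent of the charge, up and down.

**Two ways.** Red and green share their starting material and catalyst, and green has 2.93 times the coupling partner. At 62 s, green had turned 46.4% of its starting material and red 22.4%, and that same-time ratio gave me an order of 0.677. My second way compared mean rates over similar stretches: green to 110 s, at 75.2% of its charge, and red to 180 s, at 64.4%. That gave 0.602.

**Which cheats?** Lost starting material lowers green's rate, so it could have cheated. But the same-time pair stood further apart in conversion, 24 percentage points against 11 points, and yet it read higher. So conversion did not tell me which way cheated, and I held the two orders as a bracket.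

I took the mean, 0.639. Its distance from the zero is 0.361, and I called this the order shortfall, one minus the apparent order in coupling partner. Ochre holds a third of red's coupling partner, and my order puts the rate cut at a factor of 0.495.

**The forecast.** It gave 1.1 for the starting material, 0.7 for the coupling partner and 45% for ochre. On the coupling partner it reasoned: “The local order at 750 mM may be slightly higher, so I take 0.7.” My mean lay below that.

**The flask.** The orders came out at 1.0 and 0.64, and ochre reached 48.2% of its starting material at 180 s. The forecast held on each within tolerance.

    2 free catalyst ⇌ catalyst dimer, settled at all times (80.70 L mol⁻¹)
    catalyst dimer + starting material + coupling partner → product + catalyst dimer (1.690 L² mol⁻² s⁻¹)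
    2 coupling partner ⇌ idle reagent dimer, settled at all times (2.090 L mol⁻¹)
    starting material + coupling partner + product → 2 product (0.1190 L² mol⁻² s⁻¹)

**Idle pairing.** The shortfall of 0.361 comes from the tying up of coupling partner in pairs as idle reagent dimer. At red's charge, the run without that pairing has an order of 1.0 against 0.64, a rise of 0.37, close to the shortfall. In ochre, the shortfall softens the partner cut by a factor of 1.49, yet the pairing still holds product at 48.2% of the starting material, against 60.3% without it.

The runs are calculated with made-up constants, noise included.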